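Ring A is numbered C1 (C–OMe), C2, C3, C4 (C–Br), C5, C6 (C–OAr). Its two neighbouring oxygens at C1 and C6 and the bromine at C4, para to C1, are exploited by cutting the C2–C3 and C4–C5 bonds: a 1-amino-2-aryloxy-3-siloxybutadiene that already carries ring B on oxygen adds to 1-bromovinyl phenyl sulfoxide, a bromoacetylene equivalent. One cycloaddition closes ring A, sets C1 as carbonyl and C6 as enol aryl ether, and puts bromine on C4. The diene comes from a hindered dibromophenol by alkylation at an sp3 carbon, so no O-arylation is needed. Loss of benzenesulfenic acid, O-methylation and debenzylation finish the synthesis.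

Key step: step 6

Remark: all sulfoxides are used as racemates and the carbon stereocentres of 11 and 12 are left as mixtures, because the target is achiral and every one of them is destroyed by the end of step 7.

Step 1
Reactants: 1 2-(benzyloxy)phenol
Product: 2 2-(benzyloxy)-4,6-dibromophenol
Conditions: NBS (2.1 equiv), i-Pr2NH (10 mol%), CH2Cl2, 0 °C to rt, dark
Reagents that add atoms: N-bromosuccinimide, O=C1CCC(=O)N1Br
Why: Electrophilic aromatic bromination is steered by the free hydroxyl group, a stronger donor than the benzyloxy group, so bromine should enter the open ortho position and then the para position of the phenol, while the unactivated benzyl ring is left alone.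

Step 2
Reactants: 2 2-(benzyloxy)-4,6-dibromophenol; 3 chloroacetone
Product: 4 1-[2-(benzyloxy)-4,6-dibromophenoxy]propan-2-one
Conditions: K2CO3, KI (cat.), acetone, reflux
Reagents that add atoms: none
Why: Williamson ether synthesis, in which the hindered, doubly ortho-substituted phenoxide attacks the unhindered primary carbon of the α-halo ketone (SN2, helped by the carbonyl group and by iodide exchange).

Step 3
Reactants: 4 1-[2-(benzyloxy)-4,6-dibromophenoxy]propan-2-one; 5 N,N-dimethylformamide dimethyl acetal
Product: 6 (3Z)-3-[2-(benzyloxy)-4,6-dibromophenoxy]-4-(dimethylamino)but-3-en-2-one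
Conditions: toluene, 90 °C, MeOH distilled off
Reagents that add atoms: none
Why: Enaminone formation with an amide acetal should take place at the methylene flanked by the carbonyl and the aryloxy oxygen, the more acidic α-position, with loss of two molecules of methanol; the dimethylamino group settles trans to the acetyl group, which is the Z descriptor because the aryloxy oxygen outranks carbon.

Step 4
Reactants: 6 (3Z)-3-[2-(benzyloxy)-4,6-dibromophenoxy]-4-(dimethylamino)but-3-en-2-one
Product: 7 (1Z)-2-[2-(benzyloxy)-4,6-dibromophenoxy]-3-[(tert-butyldimethylsilyl)oxy]-N,N-dimethylbuta-1,3-dien-1-amine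
Conditions: KN(SiMe3)2, THF, −78 °C; TBSCl, −78 °C to rt; filtered under argon and used crude
Reagents that add atoms: tert-butyldimethylsilyl chloride, CC(C)(C)[Si](C)(C)Cl
Why: Kinetic deprotonation of the acetyl methyl group of the vinylogous amide and O-silylation of the cross-conjugated enolate is the standard silyl enol ether formation that gives 1-amino-3-siloxybutadienes, and the enamine double-bond geometry of 6 is carried over unchanged.

Step 5
Reactants: 8 phenyl vinyl sulfoxide
Product: 10 rac-1-bromovinyl phenyl sulfoxide, via 1,2-dibromoethyl phenyl sulfoxide 9 (not isolated)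
Conditions: Br2, CH2Cl2, 0 °C to rt; then Et3N, 0 °C
Reagents that add atoms: bromine, BrBr
Why: Bromination–dehydrobromination of a vinyl sulfoxide: bromine adds to the vinyl group, then the base removes the most acidic hydrogen (on the carbon bearing sulfur and bromine) and the bromide on the neighbouring CH2 leaves, which should give the 1-bromo isomer.

Step 6
Reactants: 7 (1Z)-2-[2-(benzyloxy)-4,6-dibromophenoxy]-3-[(tert-butyldimethylsilyl)oxy]-N,N-dimethylbuta-1,3-dien-1-amine; 10 rac-1-bromovinyl phenyl sulfoxide
Product: 12 rac-2-[2-(benzyloxy)-4,6-dibromophenoxy]-4-bromo-4-(phenylsulfinyl)cyclohex-2-en-1-one (diastereomer mixture), via silyl enol ether cycloadduct 11 (not isolated)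
Conditions: toluene (1 M), rt to 45 °C; then 1 M HCl, THF, 0 °C
Reagents that add atoms: none
Why: The electron-rich diene 7 and the acceptor alkene 10 should combine in a concerted but asynchronous normal-demand [4+2] cycloaddition in which the CH2 terminus of the diene (C2 of ring A), which carries the largest HOMO coefficient, bonds to the unsubstituted CH2 of 10 (C3) while the amino-bearing terminus (C5) bonds to the carbon holding bromine and sulfur (C4). The closest known reaction type is the Diels–Alder reaction of 1-amino-3-siloxybutadienes with α-substituted acceptor alkenes to give 4,4-disubstituted cyclohexenones, combined with the established use of vinyl sulfoxides as dienophiles. Ring A is closed by this one intermolecular cycloaddition, both new σ-bonds (C2–C3 and C4–C5) arising in the same six-electron transition state. Dilute acid then hydrolyses the silyl enol ether to the C1 ketone and the protonated dimethylamino group leaves C5 by E1cB elimination through the enol, which gives the C5=C6 enone; the cold quench without isolation keeps the neighbouring amine from displacing bromide. The stereocentre formed at C4 (and the transient one at C5) is not controlled, so 12 is expected as a mixture of diastereomers relative to the racemic sulfur centre, which does no harm because C4 becomes sp2 in step 7. The only selectivity needed is regiochemical, and the amino group, the strongest donor of the diene, secures it by directing its own carbon to the acceptor-bearing carbon of the dienophile, which places bromine para to the C1 carbonyl.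

Step 7
Reactants: 12 rac-2-[2-(benzyloxy)-4,6-dibromophenoxy]-4-bromo-4-(phenylsulfinyl)cyclohex-2-en-1-one
Product: 14 2-[2-(benzyloxy)-4,6-dibromophenoxy]-4-bromophenol, via 4-bromocyclohexa-2,4-dienone 13 (not isolated)
Conditions: toluene (degassed), 100 °C
Reagents that add atoms: none
Why: Thermal syn-elimination of the sulfoxide (Ei, five-membered cyclic transition state) can only take a cis hydrogen from the sp3 carbon C3 of ring A, so benzenesulfenic acid should leave while bromine stays on C4, and the 2,4-dienone 13 then enolises to the aromatic phenol; no thiophile or base is added, so the reversible [2,3] shift of the allylic sulfoxide stays unproductive and dehydrobromination is not promoted.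

Step 8
Reactants: 14 2-[2-(benzyloxy)-4,6-dibromophenoxy]-4-bromophenol
Product: 15 1-(benzyloxy)-3,5-dibromo-2-(5-bromo-2-methoxyphenoxy)benzene
Conditions: MeI, K2CO3, acetone, 50 °C
Reagents that add atoms: iodomethane, CI
Why: Williamson O-methylation of the only free phenol (the C1 hydroxyl of ring A) by SN2 at the methyl group.

Step 9
Reactants: 15 1-(benzyloxy)-3,5-dibromo-2-(5-bromo-2-methoxyphenoxy)benzene
Product: 16 3,5-dibromo-2-(5-bromo-2-methoxyphenoxy)phenol
Conditions: BCl3, pentamethylbenzene, CH2Cl2, −78 °C; then H2O
Reagents that add atoms: none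
Why: Lewis acid debenzylation, in which boron trichloride coordinates the benzylic ether oxygen and the benzyl cation equivalent is captured by pentamethylbenzene (Friedel–Crafts alkylation), should leave the aryl methyl ether, the diaryl ether and the three C–Br bonds untouched at −78 °C.

Compound list
1 | 2-(benzyloxy)phenol | Oc1ccccc1OCc1ccccc1 | starting material
2 | 2-(benzyloxy)-4,6-dibromophenol | Oc1c(OCc2ccccc2)cc(Br)cc1Br | intermediate
3 | chloroacetone (1-chloropropan-2-one) | CC(=O)CCl | starting material
4 | 1-[2-(benzyloxy)-4,6-dibromophenoxy]propan-2-one | CC(=O)COc1c(OCc2ccccc2)cc(Br)cc1Br | intermediate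
5 | N,N-dimethylformamide dimethyl acetal | COC(OC)N(C)C | starting material
6 | (3Z)-3-[2-(benzyloxy)-4,6-dibromophenoxy]-4-(dimethylamino)but-3-en-2-one | CC(=O)/C(Oc1c(OCc2ccccc2)cc(Br)cc1Br)=C/N(C)C | intermediate
7 | (1Z)-2-[2-(benzyloxy)-4,6-dibromophenoxy]-3-[(tert-butyldimethylsilyl)oxy]-N,N-dimethylbuta-1,3-dien-1-amine | CN(C)/C=C(\Oc1c(OCc2ccccc2)cc(Br)cc1Br)C(=C)O[Si](C)(C)C(C)(C)C | intermediate
8 | phenyl vinyl sulfoxide (racemic) | C=CS(=O)c1ccccc1 | starting material
9 | 1,2-dibromoethyl phenyl sulfoxide (racemic, mixture of diastereomers, configuration not defined) | BrCC(Br)S(=O)c1ccccc1 | intermediate (not isolated)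
10 | rac-1-bromovinyl phenyl sulfoxide (one enantiomer drawn) | C=C(Br)[S@@](=O)c1ccccc1 | intermediate
11 | 2-[2-(benzyloxy)-4,6-dibromophenoxy]-6-bromo-3-[(tert-butyldimethylsilyl)oxy]-N,N-dimethyl-6-(phenylsulfinyl)cyclohex-2-en-1-amine (racemic, mixture of diastereomers, configuration not defined) | CN(C)C1C(Oc2c(OCc3ccccc3)cc(Br)cc2Br)=C(O[Si](C)(C)C(C)(C)C)CCC1(Br)S(=O)c1ccccc1 | intermediate (not isolated)
12 | rac-2-[2-(benzyloxy)-4,6-dibromophenoxy]-4-bromo-4-(phenylsulfinyl)cyclohex-2-en-1-one (mixture of diastereomers, one drawn) | O=C1CC[C@](Br)([S@](=O)c2ccccc2)C=C1Oc1c(OCc2ccccc2)cc(Br)cc1Br | intermediate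
13 | 2-[2-(benzyloxy)-4,6-dibromophenoxy]-4-bromocyclohexa-2,4-dien-1-one | O=C1CC=C(Br)C=C1Oc1c(OCc2ccccc2)cc(Br)cc1Br | intermediate (not isolated)
14 | 2-[2-(benzyloxy)-4,6-dibromophenoxy]-4-bromophenol | Oc1ccc(Br)cc1Oc1c(OCc2ccccc2)cc(Br)cc1Br | intermediate
15 | 1-(benzyloxy)-3,5-dibromo-2-(5-bromo-2-methoxyphenoxy)benzene | COc1ccc(Br)cc1Oc1c(OCc2ccccc2)cc(Br)cc1Br | intermediate
16 | 3,5-dibromo-2-(5-bromo-2-methoxyphenoxy)phenol | COc1ccc(Br)cc1Oc1c(O)cc(Br)cc1Br | target

Total step count: 9. Longest linear sequence: 8 steps (steps 1, 2, 3, 4, 6, 7, 8, 9); step 5 is a one-step side branch.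

Steps most likely to fail

Step 6. The cycloaddition may stall, because the 1,1-disubstituted vinyl sulfoxide is only a moderate acceptor and the diene carries a bulky 2-aryloxy group. Meanwhile the diene may hydrolyse, or the amine of the cycloadduct may displace the neighbouring bromide before the acid quench. The fallback leaves the cycloaddition and builds the ring A phenol by nucleophilic aromatic substitution and Baeyer–Villiger oxidation. It sets out from 2: displacement of fluoride from commercial 4-bromo-2-fluorobenzaldehyde (O=Cc1ccc(Br)cc1F) with K2CO3 in DMF at 90 °C should give 2-[2-(benzyloxy)-4,6-dibromophenoxy]-4-bromobenzaldehyde F1, since fluoride ortho to the formyl group is displaced far faster than the para bromide. mCPBA in CH2Cl2 should then convert F1 by aryl migration into 2-[2-(benzyloxy)-4,6-dibromophenoxy]-4-bromophenyl formate F2, and methanolysis (cat. K2CO3, MeOH, rt) comes back to the route at 14.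

Step 7. On heating, the tertiary allylic bromide may be lost by ionisation or dehydrobromination faster than sulfenic acid is expelled, or the allylic sulfoxide may drain away through its [2,3]-shifted sulfenate. The fallback keeps the cycloaddition but takes bromine out of the elimination and introduces it afterwards by electrophilic substitution. It sets out from 7: cycloaddition with phenyl vinyl sulfoxide 8 (toluene, 60 °C) should give 2-[2-(benzyloxy)-4,6-dibromophenoxy]-3-[(tert-butyldimethylsilyl)oxy]-N,N-dimethyl-6-(phenylsulfinyl)cyclohex-2-en-1-amine F3, which is not isolated. Dilute HCl in THF should convert F3 into 2-[2-(benzyloxy)-4,6-dibromophenoxy]-4-(phenylsulfinyl)cyclohex-2-en-1-one F4. Thermolysis in toluene at 100 °C should lead through 2-[2-(benzyloxy)-4,6-dibromophenoxy]cyclohexa-2,4-dien-1-one F5 to 2-[2-(benzyloxy)-4,6-dibromophenoxy]phenol F6. One equivalent of NBS in MeCN at 0 °C should then brominate para to the free hydroxyl group (C4 of ring A), ring B being deactivated by its two bromines, and come back to the route at 14.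

Step 4. Enolisation may be incomplete, silylation may occur on carbon, or the moisture-sensitive diene, which is too heavy to distil, may hydrolyse during handling. The fallback gives up the ring construction and forms the diaryl ether by oxidative copper-catalysed O-arylation (Chan–Lam coupling). It sets out from 2: coupling with commercial (5-bromo-2-methoxyphenyl)boronic acid (COc1ccc(Br)cc1B(O)O) using Cu(OAc)2 (cat.), pyridine and 4 Å molecular sieves in CH2Cl2 under O2 at rt comes back to the route directly at 15. The aryl bromides are inert to copper under these conditions, although the doubly ortho-substituted partners are expected to couple slowly.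

Further compounds
F1 | step 6 | 2-[2-(benzyloxy)-4,6-dibromophenoxy]-4-bromobenzaldehyde | O=Cc1ccc(Br)cc1Oc1c(OCc2ccccc2)cc(Br)cc1Br
F2 | step 6 | 2-[2-(benzyloxy)-4,6-dibromophenoxy]-4-bromophenyl formate | O=COc1ccc(Br)cc1Oc1c(OCc2ccccc2)cc(Br)cc1Br
F3 | step 7 | 2-[2-(benzyloxy)-4,6-dibromophenoxy]-3-[(tert-butyldimethylsilyl)oxy]-N,N-dimethyl-6-(phenylsulfinyl)cyclohex-2-en-1-amine (racemic, mixture of diastereomers, configuration not defined) | CN(C)C1C(Oc2c(OCc3ccccc3)cc(Br)cc2Br)=C(O[Si](C)(C)C(C)(C)C)CCC1S(=O)c1ccccc1
F4 | step 7 | 2-[2-(benzyloxy)-4,6-dibromophenoxy]-4-(phenylsulfinyl)cyclohex-2-en-1-one (racemic, mixture of diastereomers, configuration not defined) | O=C1CCC(S(=O)c2ccccc2)C=C1Oc1c(OCc2ccccc2)cc(Br)cc1Br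
F5 | step 7 | 2-[2-(benzyloxy)-4,6-dibromophenoxy]cyclohexa-2,4-dien-1-one | O=C1CC=CC=C1Oc1c(OCc2ccccc2)cc(Br)cc1Br
F6 | step 7 | 2-[2-(benzyloxy)-4,6-dibromophenoxy]phenol | Oc1ccccc1Oc1c(OCc2ccccc2)cc(Br)cc1Br
F0 | step 4 | none | none
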